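**Plan**

1. Retrosynthesis: the benzyl ether and the C3=C4 double bond lead back to a 4-aryl-dihydrocoumarin and its cyclic ortho ester. The pyranone ring is then cut at C3–C4 and O1–C2 (loss of a ketene acetal), followed by C4–C1' (aryllithium plus aldehyde) and C4–C4a (formylation of ring A).
2. Enabling feature: C4 is doubly benzylic (rings A and B) and ortho to the C8a oxygen, so C4=C4a–C8a=O1 of an ortho-quinone methide is a heterodiene that takes up C3 and C2 in one [4+2] event.
3. Forward: ring A is formylated and demethylated at the oxygen that becomes O1, which is then carried as a tert-butyl carbonate. Ring B is joined as an aryllithium. Base moves the carbonate to the carbinol oxygen, so the quinone methide is released cold and without acid, which the ketene acetal and the ortho ester would not survive.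
4. 1,1-Dimethoxyethene then closes the pyran ring, the only ring formed; ortho ester hydrolysis, dehydrogenation and debenzylation finish the synthesis.
5. Stereochemistry: the target is achiral. The carbinol carbon and C4 form racemic, and C4 is erased by the dehydrogenation.

Key step: step 6

Remark: compounds 1, 6 and 10 are taken as commercial. The selectivity of step 2 rests on the known preference of chelating Lewis acids for the ortho methoxy group that is flanked by a second methoxy group.

**Route**

Step 1
Reactants: 1 1,2,3,5-tetramethoxybenzene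
Product: 3 2,3,4,6-tetramethoxybenzaldehyde, via aryl iminium chloride 2 (not isolated)
Conditions: POCl3 (1.2 equiv), DMF, 0 °C → 60 °C; then ice-water, rt
Reagents that add atoms: N,N-dimethylformamide, CN(C)C=O; water, O
Why: Vilsmeier–Haack formylation, in which the chloroiminium electrophile attacks one of the two equivalent free positions of the electron-rich arene and the iminium salt is hydrolysed on work-up.

Step 2
Reactants: 3 2,3,4,6-tetramethoxybenzaldehyde
Product: 4 2-hydroxy-3,4,6-trimethoxybenzaldehyde
Conditions: AlCl3 (1.3 equiv), CH2Cl2, 0 °C → rt; then 1 M aq. HCl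
Reagents that add atoms: none
Why: Chelation-directed Lewis-acid ether cleavage, in which AlCl3 bound to the formyl oxygen reaches only the two ortho methoxy groups and the C2 one, forced out of the ring plane between the formyl group and the C3 methoxy group, is the more basic and should be the one demethylated by chloride.

Step 3
Reactants: 4 2-hydroxy-3,4,6-trimethoxybenzaldehyde
Product: 5 tert-butyl 2-formyl-3,5,6-trimethoxyphenyl carbonate
Conditions: Boc2O (1.2 equiv), DMAP (5 mol%), i-Pr2NEt (1.2 equiv), THF, rt
Reagents that add atoms: di-tert-butyl dicarbonate, CC(C)(C)OC(=O)OC(=O)OC(C)(C)C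
Why: DMAP-catalysed O-acylation of the phenol gives the aryl carbonate, which masks the acidic OH for the organolithium step and is the latent leaving group for the quinone methide.

Step 4
Reactants: 6 5-bromo-2-methoxyphenol
Product: 7 2-(benzyloxy)-4-bromo-1-methoxybenzene
Conditions: BnBr (1.1 equiv), K2CO3 (1.5 equiv), DMF, rt
Reagents that add atoms: benzyl bromide, BrCc1ccccc1
Why: Williamson ether synthesis on the phenoxide; the benzyl ether should withstand organolithium, Grignard base, dilute acid and DDQ and leaves by hydrogenolysis at the end.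

Step 5
Reactants: 7 2-(benzyloxy)-4-bromo-1-methoxybenzene; 5 tert-butyl 2-formyl-3,5,6-trimethoxyphenyl carbonate
Product: 9 racemic tert-butyl 2-{[3-(benzyloxy)-4-methoxyphenyl](hydroxy)methyl}-3,5,6-trimethoxyphenyl carbonate, via aryllithium 8 (not isolated)
Conditions: 7 (1.05 equiv), n-BuLi (1.0 equiv), THF, −78 °C; then 5, THF, −78 °C; AcOH (1.1 equiv), −78 °C → rt
Reagents that add atoms: none
Why: Bromine–lithium exchange and 1,2-addition of the aryllithium to the aldehyde, which is far more electrophilic than the carbonate; the lithium alkoxide should not transfer the carbonate at −78 °C and is protonated cold, and the carbinol stereocentre forms racemic, which is all that is needed.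

Step 6
Reactants: 9 racemic tert-butyl 2-{[3-(benzyloxy)-4-methoxyphenyl](hydroxy)methyl}-3,5,6-trimethoxyphenyl carbonate; 10 1,1-dimethoxyethene
Product: 13 racemic 4-[3-(benzyloxy)-4-methoxyphenyl]-2,2,5,7,8-pentamethoxychroman, via benzylic carbonate phenoxide 11 (not isolated), via ortho-quinone methide 12 (not isolated)
Conditions: 10 (5 equiv), t-BuMgCl (1.05 equiv), Et2O, −78 °C → rt; then sat. aq. NaHCO3
Reagents that add atoms: none
Why: t-BuMgCl deprotonates the carbinol, the magnesium alkoxide takes over the Boc group from the neighbouring aryl carbonate, and phenoxide 11 expels tert-butyl carbonate in a 1,4-elimination, releasing ortho-quinone methide 12 cold and under base, where neither the ketene acetal nor the ortho ester is at risk. 12 then undergoes an inverse-electron-demand hetero-Diels–Alder reaction with 10, in which the CH2 terminus bonds to C4 and the quinone methide oxygen to the acetal carbon, forming C3–C4 and O1–C2. The closest known reaction type is the base-triggered release of ortho-quinone methides from ortho-OBoc benzylic alcohols and their [4+2] capture by enol ethers and ketene acetals to give chroman ketals. The pyran ring closes by this [4+2] cycloaddition (in the stepwise limit a 6-exo-trig attack of the phenoxide oxygen on the dioxocarbenium carbon), and ring A regains its aromaticity. C4 is the only new stereocentre; nothing controls it, it forms racemic and is erased in step 8. The step needs regioselectivity only, secured by the polarity match between C4 (electrophilic, stabilised by ring B and the 5- and 7-methoxy groups) and the nucleophilic CH2 of the ketene acetal, while the excess of 10 should outrun dimerisation of 12.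

Step 7
Reactants: 13 racemic 4-[3-(benzyloxy)-4-methoxyphenyl]-2,2,5,7,8-pentamethoxychroman
Product: 15 racemic 4-[3-(benzyloxy)-4-methoxyphenyl]-5,7,8-trimethoxychroman-2-one, via hydroxy ester 14 (not isolated)
Conditions: 1 M aq. HCl, THF, rt; then TsOH·H2O (5 mol%), PhMe, 80 °C
Reagents that add atoms: water, O
Why: Ortho ester hydrolysis through the dioxocarbenium ion opens at the phenol oxygen to hydroxy ester 14, which recloses under acid catalysis with loss of methanol to the six-membered aryl lactone (lactonisation); C4 stays racemic.

Step 8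
Reactants: 15 racemic 4-[3-(benzyloxy)-4-methoxyphenyl]-5,7,8-trimethoxychroman-2-one
Product: 16 4-[3-(benzyloxy)-4-methoxyphenyl]-5,7,8-trimethoxy-2H-chromen-2-one
Conditions: DDQ (1.5 equiv), 1,4-dioxane, 100 °C
Reagents that add atoms: none
Why: DDQ dehydrogenation, in which hydride abstraction from the doubly benzylic C4–H and loss of the C3 proton give the conjugated coumarin, the standard passage from 4-aryl-dihydrocoumarins to 4-arylcoumarins, and remove the C4 stereocentre.

Step 9
Reactants: 16 4-[3-(benzyloxy)-4-methoxyphenyl]-5,7,8-trimethoxy-2H-chromen-2-one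
Product: 17 4-(3-hydroxy-4-methoxyphenyl)-5,7,8-trimethoxy-2H-chromen-2-one (3'-hydroxy-5,7,8,4'-tetramethoxy-4-phenylcoumarin)
Conditions: H2 (1 atm), Pd/C (10 wt%), EtOAc, rt
Reagents that add atoms: none
Why: Catalytic hydrogenolysis of the benzyl aryl ether; the trisubstituted, conjugated C3–C4 double bond, shielded by ring B and the 5-methoxy group, should be reduced much more slowly, so the reaction is stopped once one equivalent of hydrogen is taken up.

**Compound list**

1 | 1,2,3,5-tetramethoxybenzene | COc1cc(OC)c(OC)c(OC)c1 | starting material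
2 | N-[(2,3,4,6-tetramethoxyphenyl)methylidene]-N-methylmethanaminium chloride | COc1cc(OC)c(OC)c(OC)c1C=[N+](C)C.[Cl-] | intermediate (not isolated)
3 | 2,3,4,6-tetramethoxybenzaldehyde | COc1cc(OC)c(OC)c(OC)c1C=O | intermediate
4 | 2-hydroxy-3,4,6-trimethoxybenzaldehyde | COc1cc(OC)c(OC)c(O)c1C=O | intermediate
5 | tert-butyl 2-formyl-3,5,6-trimethoxyphenyl carbonate | COc1cc(OC)c(OC)c(OC(=O)OC(C)(C)C)c1C=O | intermediate
6 | 5-bromo-2-methoxyphenol | COc1ccc(Br)cc1O | starting material
7 | 2-(benzyloxy)-4-bromo-1-methoxybenzene | COc1ccc(Br)cc1OCc1ccccc1 | intermediate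
8 | [3-(benzyloxy)-4-methoxyphenyl]lithium | [Li]c1ccc(OC)c(OCc2ccccc2)c1 | intermediate (not isolated)
9 | racemic tert-butyl 2-{[3-(benzyloxy)-4-methoxyphenyl](hydroxy)methyl}-3,5,6-trimethoxyphenyl carbonate | COc1ccc(C(O)c2c(OC(=O)OC(C)(C)C)c(OC)c(OC)cc2OC)cc1OCc1ccccc1 | intermediate
10 | 1,1-dimethoxyethene | C=C(OC)OC | starting material
11 | racemic chloromagnesium 2-{[3-(benzyloxy)-4-methoxyphenyl][(tert-butoxycarbonyl)oxy]methyl}-3,5,6-trimethoxyphenolate | COc1ccc(C(OC(=O)OC(C)(C)C)c2c([O-])c(OC)c(OC)cc2OC)cc1OCc1ccccc1.[Mg+2].[Cl-] | intermediate (not isolated)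
12 | 6-[3-(benzyloxy)-4-methoxybenzylidene]-2,3,5-trimethoxycyclohexa-2,4-dien-1-one (double-bond geometry immaterial, both isomers converge) | COc1ccc(C=C2C(=O)C(OC)=C(OC)C=C2OC)cc1OCc1ccccc1 | intermediate (not isolated)
13 | racemic 4-[3-(benzyloxy)-4-methoxyphenyl]-2,2,5,7,8-pentamethoxychroman | COc1ccc(C2CC(OC)(OC)Oc3c(OC)c(OC)cc(OC)c23)cc1OCc1ccccc1 | intermediate
14 | racemic methyl 3-[3-(benzyloxy)-4-methoxyphenyl]-3-(2-hydroxy-3,4,6-trimethoxyphenyl)propanoate | COC(=O)CC(c1ccc(OC)c(OCc2ccccc2)c1)c1c(O)c(OC)c(OC)cc1OC | intermediate (not isolated)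
15 | racemic 4-[3-(benzyloxy)-4-methoxyphenyl]-5,7,8-trimethoxychroman-2-one | COc1ccc(C2CC(=O)Oc3c(OC)c(OC)cc(OC)c23)cc1OCc1ccccc1 | intermediate
16 | 4-[3-(benzyloxy)-4-methoxyphenyl]-5,7,8-trimethoxy-2H-chromen-2-one | COc1ccc(-c2cc(=O)oc3c(OC)c(OC)cc(OC)c23)cc1OCc1ccccc1 | intermediate
17 | 4-(3-hydroxy-4-methoxyphenyl)-5,7,8-trimethoxy-2H-chromen-2-one | COc1ccc(-c2cc(=O)oc3c(OC)c(OC)cc(OC)c23)cc1O | target

**Count**

Total steps: 9. Longest linear sequence: 8 steps (steps 1, 2, 3, 5, 6, 7, 8, 9 from compound 1); step 4 is the one-step side branch.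

**Steps most likely to fail**

Step 6. The quinone methide, stabilised by three donor groups, may be released but combine too slowly with the ketene acetal, so that it dimerises or is captured by tert-butoxide. The fallback replaces the cycloaddition by a stepwise conjugate addition and sets out from 9. Compound 9 is treated with t-BuMgCl at −78 °C in the presence of the sodium enolate of dimethyl malonate (NaH, THF) and warmed to rt. The soft carbanion should add to C4 of 12 and give, after protic work-up, dimethyl 2-{[3-(benzyloxy)-4-methoxyphenyl](2-hydroxy-3,4,6-trimethoxyphenyl)methyl}malonate F1. Krapcho demethoxycarbonylation (LiCl, wet DMSO, 150 °C) then removes one ester group and returns to the route at hydroxy ester 14, which is lactonised to 15 with TsOH as in step 7.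

Step 5. Carbonate transfer may set in during the addition or the quench. The quinone methide would then be released with no trap present and would consume a second aryllithium at C4. The fallback gives up the isolation of 9 and sets out from 5 and 7. The aryllithium 8 is added to 5 at −78 °C with 10 (5 equiv) already in the flask; without a quench, MgBr2·OEt2 is added and the mixture is warmed to rt. The alkoxide of 9 should then pass through 11 and 12 to the cycloadduct in the same flask, so that an early release of the quinone methide becomes productive. The fallback returns at 13 and makes no new compound (F0).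

Step 2. Regiocontrol may be lost by cleavage of the C6 methoxy group, or a second demethylation may occur at C3. The fallback fixes the free oxygen by construction; it replaces 1 and 3 and returns at 4.
- Commercial 2-hydroxy-4,6-dimethoxybenzaldehyde F2 is benzylated (BnBr, K2CO3, DMF) to 2-(benzyloxy)-4,6-dimethoxybenzaldehyde F3.
- Baeyer–Villiger oxidation (mCPBA, CH2Cl2) gives 2-(benzyloxy)-4,6-dimethoxyphenyl formate F4, which is saponified (KOH, aq. MeOH) to 2-(benzyloxy)-4,6-dimethoxyphenol F5.
- Methylation (MeI, K2CO3, acetone) gives 1-(benzyloxy)-2,3,5-trimethoxybenzene F6, and hydrogenolysis (H2, Pd/C, EtOAc) frees 2,3,5-trimethoxyphenol F7.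
- The only free ortho position of F7 is formylated by the magnesium-mediated ortho-specific method (MgCl2, Et3N, paraformaldehyde, MeCN, reflux) to give 4.

**Further compounds**

F1 | step 6 | racemic dimethyl 2-{[3-(benzyloxy)-4-methoxyphenyl](2-hydroxy-3,4,6-trimethoxyphenyl)methyl}malonate | COC(=O)C(C(=O)OC)C(c1ccc(OC)c(OCc2ccccc2)c1)c1c(O)c(OC)c(OC)cc1OC
F0 | step 5 | none | none
F2 | step 2 | 2-hydroxy-4,6-dimethoxybenzaldehyde | COc1cc(O)c(C=O)c(OC)c1
F3 | step 2 | 2-(benzyloxy)-4,6-dimethoxybenzaldehyde | COc1cc(OCc2ccccc2)c(C=O)c(OC)c1
F4 | step 2 | 2-(benzyloxy)-4,6-dimethoxyphenyl formate | COc1cc(OCc2ccccc2)c(OC=O)c(OC)c1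
F5 | step 2 | 2-(benzyloxy)-4,6-dimethoxyphenol | COc1cc(OCc2ccccc2)c(O)c(OC)c1
F6 | step 2 | 1-(benzyloxy)-2,3,5-trimethoxybenzene | COc1cc(OCc2ccccc2)c(OC)c(OC)c1
F7 | step 2 | 2,3,5-trimethoxyphenol | COc1cc(O)c(OC)c(OC)c1
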